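Everything rests on cutting ring C at C2–C3. In the open form C2 is a methylene that is benzylic to the electron-rich ring B and bonded to O1. It is the sixth atom of the chain C3–C4–C4a–C8a–O1–C2, so a rhodium carbenoid raised at C3 finds this one activated C–H site and no other. With a chiral Rh(II) carboxylate, a single operation makes C2–C3, closes the pyranone ring and picks one of the two enantiotopic hydrogens, which fixes (2S). The substrate is a tetra-silylated aryl diazomethyl ketone whose ring A already carries the C8 prenyl group and, on O1, the complete ring B benzyl unit.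

Key step: step 10

Assumption: the sense of induction of the prolinate catalyst on this substrate cannot be predicted with confidence. The route is written with whichever of the two equally available ligand enantiomers furnishes (2S), as indicated by the CD spectrum of the insertion product.

Remarks on the design (TBS = tert-butyldimethylsilyl, TBSO = its ether)
- Configuration: at C2 the priorities are O1 > C1' > C3 > H, so the tag in the target corresponds to (2S).
- Protecting groups: all four phenols are TBS ethers.
  - On O5, silicon stands where an O–C–H would offer a second 1,6 site.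
  - The silyl groups make the diazoketone soluble in hexane, the medium in which prolinate catalysts are at their most selective.
  - They leave together under weakly acidic fluoride, so no phenoxide forms that could open the flavanone to the chalcone.
- Order of events: the prenyl group is put on ring A by C-alkylation before the ether bond is made.
  - The heat- and acid-sensitive 2,4-disilyloxybenzyl aryl ether is therefore never heated.
  - Only the hydroxyl wedged between acetyl and prenyl is left free for etherification, which fixes 8-prenyl over 6-prenyl.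
- Alkenes: the prenyl group could meet the carbenoid only through a meta-bridged ring, and the vinyl group only through a macrocycle. Only bimolecular cyclopropanation has to be suppressed, and dilution does that.

Step 1
Reactants: 1 2,4,6-trihydroxyacetophenone; 2 prenyl bromide (1-bromo-3-methylbut-2-ene)
Product: 3 1-[2,4,6-trihydroxy-3-(3-methylbut-2-en-1-yl)phenyl]ethan-1-one
Conditions: KOH (1.0 equiv), H2O, 0 °C → rt; 2 (0.9 equiv) added slowly
Reagents that add atoms: none
Why: C-alkylation of the ambident phloroglucinol-type phenoxide in water, where solvation of oxygen steers the soft allylic bromide to carbon, the two free ring positions being equivalent and the deficit of 2 limiting double prenylation.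

Step 2
Reactants: 3 1-[2,4,6-trihydroxy-3-(3-methylbut-2-en-1-yl)phenyl]ethan-1-one
Product: 4 1-[4,6-bis(TBSO)-2-hydroxy-3-(3-methylbut-2-en-1-yl)phenyl]ethan-1-one
Conditions: TBSCl (2.2 equiv), imidazole, DMF, 0 °C → rt
Reagents that add atoms: tert-butyldimethylsilyl chloride, CC(C)(C)[Si](C)(C)Cl
Why: Sterically controlled silyl ether formation, in which the unchelated 4-OH reacts first and the chelated hydroxyl next to H-5 reacts ahead of the one between acetyl and prenyl, which stays as the hydrogen-bonded phenol.

Step 3
Reactants: 5 2,4-dihydroxybenzaldehyde; 2 prenyl bromide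
Product: 6 2-hydroxy-4-[(3-methylbut-2-en-1-yl)oxy]benzaldehyde
Conditions: K2CO3 (1.0 equiv), acetone, reflux
Reagents that add atoms: none
Why: Williamson ether synthesis, selective for the more acidic 4-OH because 2-OH is held in a hydrogen bond to the formyl group.

Step 4
Reactants: 6 2-hydroxy-4-[(3-methylbut-2-en-1-yl)oxy]benzaldehyde
Product: 7 2-(TBSO)-4-[(3-methylbut-2-en-1-yl)oxy]benzaldehyde
Conditions: TBSCl, imidazole, DMF, rt
Reagents that add atoms: tert-butyldimethylsilyl chloride, CC(C)(C)[Si](C)(C)Cl
Why: Imidazole-promoted silylation of a salicylaldehyde-type phenol, which also places a bulky group next to C3 and so prepares the regiochemistry of the next step.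

Step 5
Reactants: 7 2-(TBSO)-4-[(3-methylbut-2-en-1-yl)oxy]benzaldehyde
Product: 9 2-(TBSO)-4-hydroxy-5-(2-methylbut-3-en-2-yl)benzaldehyde, via Claisen ortho-dienone 8 (not isolated)
Conditions: PhNEt2, 200 °C, sealed tube, Ar
Reagents that add atoms: none
Why: Aromatic Claisen rearrangement, whose [3,3]-shift inverts the allyl unit and delivers the 1,1-dimethylallyl group to C5 (C3 is walled off by the neighbouring silyl ether), after which dienone 8 tautomerises and the weakly basic solvent holds back acid-catalysed ring closure of the product.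

Step 6
Reactants: 9 2-(TBSO)-4-hydroxy-5-(2-methylbut-3-en-2-yl)benzaldehyde
Product: 10 2,4-bis(TBSO)-5-(2-methylbut-3-en-2-yl)benzaldehyde
Conditions: TBSOTf, 2,6-lutidine, CH2Cl2, 0 °C
Reagents that add atoms: tert-butyldimethylsilyl triflate, CC(C)(C)[Si](C)(C)OS(=O)(=O)C(F)(F)F
Why: Silylation with a silyl triflate and a hindered pyridine base, which is reactive enough for a phenol flanked by a tertiary alkyl group and leaves the non-enolisable aldehyde unchanged after aqueous work-up.

Step 7
Reactants: 10 2,4-bis(TBSO)-5-(2-methylbut-3-en-2-yl)benzaldehyde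
Product: 11 [2,4-bis(TBSO)-5-(2-methylbut-3-en-2-yl)phenyl]methanol
Conditions: DIBAL-H (1.1 equiv), CH2Cl2, −78 °C; aq Rochelle salt
Reagents that add atoms: none
Why: 1,2-Reduction of the aldehyde by an aluminium hydride, whose aluminium alkoxide at −78 °C is too weak a nucleophile to draw the neighbouring aryl silyl group onto the benzylic oxygen and which does not hydroaluminate the alkene.

Step 8
Reactants: 4 1-[4,6-bis(TBSO)-2-hydroxy-3-(3-methylbut-2-en-1-yl)phenyl]ethan-1-one; 11 [2,4-bis(TBSO)-5-(2-methylbut-3-en-2-yl)phenyl]methanol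
Product: 12 1-[2-{[2,4-bis(TBSO)-5-(2-methylbut-3-en-2-yl)phenyl]methoxy}-4,6-bis(TBSO)-3-(3-methylbut-2-en-1-yl)phenyl]ethan-1-one
Conditions: PPh3, DIAD (added last), THF, 0 °C → rt
Reagents that add atoms: none
Why: Mitsunobu etherification, in which the only free phenol displaces the primary benzylic oxyphosphonium ion under neutral conditions that spare the aryl silyl ethers and avoid an unstable electron-rich benzyl halide.

Step 9
Reactants: 12 1-[2-{[2,4-bis(TBSO)-5-(2-methylbut-3-en-2-yl)phenyl]methoxy}-4,6-bis(TBSO)-3-(3-methylbut-2-en-1-yl)phenyl]ethan-1-one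
Product: 14 2-diazo-1-[2-{[2,4-bis(TBSO)-5-(2-methylbut-3-en-2-yl)phenyl]methoxy}-4,6-bis(TBSO)-3-(3-methylbut-2-en-1-yl)phenyl]ethan-1-one, via trifluoroacetyl ketone 13 (not isolated)
Conditions: (i) LiHMDS (1.1 equiv), THF, −78 °C; CF3CO2CH2CF3, −78 °C; AcOH quench; (ii) p-ABSA, Et3N, MeCN–THF, rt
Reagents that add atoms: 2,2,2-trifluoroethyl trifluoroacetate, O=C(OCC(F)(F)F)C(F)(F)F (trifluoroacetyl group of 13 only); 4-acetamidobenzenesulfonyl azide, CC(=O)Nc1ccc(cc1)S(=O)(=O)N=[N+]=[N-] (the two nitrogen atoms of 14)
Why: Detrifluoroacetylative Regitz-type diazo transfer, in which the methyl ketone enolate is acylated at −78 °C (the twisted 2,6-disubstituted aryl ketone keeps the enolate oxygen away from the ortho silyl group) and the activated 1,3-dicarbonyl 13 takes the diazo group from the sulfonyl azide while passing its trifluoroacetyl group to the sulfonamide nitrogen.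

Step 10
Reactants: 14 2-diazo-1-[2-{[2,4-bis(TBSO)-5-(2-methylbut-3-en-2-yl)phenyl]methoxy}-4,6-bis(TBSO)-3-(3-methylbut-2-en-1-yl)phenyl]ethan-1-one
Product: 15 (2S)-2-[2,4-bis(TBSO)-5-(2-methylbut-3-en-2-yl)phenyl]-5,7-bis(TBSO)-8-(3-methylbut-2-en-1-yl)-2,3-dihydro-4H-chromen-4-one
Conditions: Rh2(DOSP)4 (2 mol %) of the enantiomeric series that gives (2S), hexane, 4 Å MS, 0 °C; 14 added by syringe pump over 6 h (final 5 mM)
Reagents that add atoms: none
Why: Rh(II) binds the diazo carbon, nitrogen leaves, and the acceptor-only carbenoid at C3 takes up a C2–H bond in one kinetic step in which hydride transfer runs ahead of C–C bonding, the developing positive charge at C2 being carried by O1 and by the 2',4'-disilyloxyaryl group. The closest known reaction type is the chiral Rh(II) carboxylate-catalysed C–H insertion of 2-alkoxy- and 2-benzyloxyaryl α-diazoketones to 2-substituted chroman-4-ones, for which N-arylsulfonylprolinate ligands are the proven family. Ring C closes as a six-membered ring by 1,6-insertion (carbenoid carbon counted as atom 1), a five-membered alternative being excluded because atom 5 of the tether is O1 and has no hydrogen. C2 is set by the catalyst alone, since 14 has no stereogenic element and the prolinate pocket must tell apart the two enantiotopic hydrogens of the OCH2 group. Site selectivity is secured by the substrate, because O5 bears silicon, the prenyl CH2 could be reached only through a meta-bridged ring and both alkenes lie outside cyclisation range, so that slow addition at high dilution should be enough against bimolecular cyclopropanation and carbene dimerisation. Chemoselectivity against capture of the carbenoid by O1 and a Stevens 1,2-benzyl shift to a benzofuran-3-one rests on the low basicity of O1, whose lone pair is drawn into the acylated ring A, on rhodium in place of copper, and on the non-polar solvent, which disfavours the zwitterionic ylide.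

Step 11
Reactants: 15 (2S)-2-[2,4-bis(TBSO)-5-(2-methylbut-3-en-2-yl)phenyl]-5,7-bis(TBSO)-8-(3-methylbut-2-en-1-yl)-2,3-dihydro-4H-chromen-4-one
Product: 16 (2S)-2-[2,4-dihydroxy-5-(2-methylbut-3-en-2-yl)phenyl]-5,7-dihydroxy-8-(3-methylbut-2-en-1-yl)-2,3-dihydro-4H-chromen-4-one (AChE-IN-17)
Conditions: Et3N·3HF (excess), THF, 0 °C → rt; pH 6 phosphate work-up
Reagents that add atoms: none
Why: Fluoride-mediated desilylation in a weakly acidic medium, which frees the four phenols without forming phenoxides (no retro-oxa-Michael opening, hence no loss of configuration at C2) and is too mild to cyclise either prenyl-type group onto its neighbouring phenol.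

Compound list
1 | 2,4,6-trihydroxyacetophenone | CC(=O)c1c(O)cc(O)cc1O | starting material
2 | prenyl bromide | CC(C)=CCBr | starting material
3 | 1-[2,4,6-trihydroxy-3-(3-methylbut-2-en-1-yl)phenyl]ethan-1-one | CC(=O)c1c(O)cc(O)c(CC=C(C)C)c1O | intermediate
4 | 1-[4,6-bis(TBSO)-2-hydroxy-3-(3-methylbut-2-en-1-yl)phenyl]ethan-1-one | CC(=O)c1c(O[Si](C)(C)C(C)(C)C)cc(O[Si](C)(C)C(C)(C)C)c(CC=C(C)C)c1O | intermediate
5 | 2,4-dihydroxybenzaldehyde | O=Cc1ccc(O)cc1O | starting material
6 | 2-hydroxy-4-[(3-methylbut-2-en-1-yl)oxy]benzaldehyde | O=Cc1ccc(OCC=C(C)C)cc1O | intermediate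
7 | 2-(TBSO)-4-[(3-methylbut-2-en-1-yl)oxy]benzaldehyde | O=Cc1ccc(OCC=C(C)C)cc1O[Si](C)(C)C(C)(C)C | intermediate
8 | 6-(TBSO)-3-(2-methylbut-3-en-2-yl)-4-oxocyclohexa-1,5-diene-1-carbaldehyde (racemic, not isolated) | O=CC1=CC(C(C)(C)C=C)C(=O)C=C1O[Si](C)(C)C(C)(C)C | intermediate
9 | 2-(TBSO)-4-hydroxy-5-(2-methylbut-3-en-2-yl)benzaldehyde | O=Cc1cc(C(C)(C)C=C)c(O)cc1O[Si](C)(C)C(C)(C)C | intermediate
10 | 2,4-bis(TBSO)-5-(2-methylbut-3-en-2-yl)benzaldehyde | O=Cc1cc(C(C)(C)C=C)c(O[Si](C)(C)C(C)(C)C)cc1O[Si](C)(C)C(C)(C)C | intermediate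
11 | [2,4-bis(TBSO)-5-(2-methylbut-3-en-2-yl)phenyl]methanol | OCc1cc(C(C)(C)C=C)c(O[Si](C)(C)C(C)(C)C)cc1O[Si](C)(C)C(C)(C)C | intermediate
12 | ring A methyl ketone bearing the ring B benzyl ether, tetra-TBS | CC(=O)c1c(O[Si](C)(C)C(C)(C)C)cc(O[Si](C)(C)C(C)(C)C)c(CC=C(C)C)c1OCc2cc(C(C)(C)C=C)c(O[Si](C)(C)C(C)(C)C)cc2O[Si](C)(C)C(C)(C)C | intermediate
13 | 4,4,4-trifluoro-1-aryl-butane-1,3-dione derived from 12 (not isolated) | O=C(CC(=O)c1c(O[Si](C)(C)C(C)(C)C)cc(O[Si](C)(C)C(C)(C)C)c(CC=C(C)C)c1OCc2cc(C(C)(C)C=C)c(O[Si](C)(C)C(C)(C)C)cc2O[Si](C)(C)C(C)(C)C)C(F)(F)F | intermediate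
14 | ring A diazomethyl ketone bearing the ring B benzyl ether, tetra-TBS | [N-]=[N+]=CC(=O)c1c(O[Si](C)(C)C(C)(C)C)cc(O[Si](C)(C)C(C)(C)C)c(CC=C(C)C)c1OCc2cc(C(C)(C)C=C)c(O[Si](C)(C)C(C)(C)C)cc2O[Si](C)(C)C(C)(C)C | intermediate
15 | (2S)-tetra-TBS flavanone | C=CC(C)(C)c1cc([C@@H]2CC(=O)c3c(O[Si](C)(C)C(C)(C)C)cc(O[Si](C)(C)C(C)(C)C)c(CC=C(C)C)c3O2)c(O[Si](C)(C)C(C)(C)C)cc1O[Si](C)(C)C(C)(C)C | intermediate
16 | AChE-IN-17, (2S)-flavanone | C=CC(C)(C)c1cc([C@@H]2CC(=O)c3c(O)cc(O)c(CC=C(C)C)c3O2)c(O)cc1O | target

Total step count: 11. Longest linear sequence: 9 steps (5 → 16, steps 3–11). The ring A branch (steps 1–2) joins at step 8.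

Steps most likely to fail

1. Step 10. Two things may go wrong.
   - The carbenoid may be captured by the O1 lone pair, and the electron-rich benzyl group may then migrate, so that a five-membered ring forms instead of ring C.
   - The catalyst may discriminate poorly between the two C2 hydrogens, as is common for acceptor-only carbenoids.

   The fallback sets out from 4 and 10 and comes back at 15. It closes ring C at O1–C2 instead and obtains the enantiomer by catalytic kinetic resolution. Double deprotonation of 4 (LiHMDS, 2.2 equiv, THF, −78 °C), aldol addition to 10 and a cold AcOH quench should give the racemic β-hydroxy ketone F1. Intramolecular Mitsunobu etherification (PPh3, DIAD, THF, 0 °C) should then give the racemic tetra-TBS flavanone F2. Asymmetric transfer hydrogenation with a Cp*Rh(TsDPEN) catalyst (HCO2H/Et3N, EtOAc, rt) is run to about half conversion, using the catalyst enantiomer that consumes the (2R) ketone. It should convert that enantiomer into the (2R,4R)-cis-flavan-4-ol F3 and leave 15, which is separated by chromatography.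

2. Step 8. The crowded, chelated phenol may react too slowly. The easily ionised benzylic oxyphosphonium ion would then be consumed by alkylation of the hydrazide or of the free ring A carbon.

   The fallback sets out from 11 (with 4) and comes back at 12. It replaces the phosphonium electrophile by an η3-benzylpalladium species. Methyl chloroformate and pyridine (CH2Cl2, 0 °C) should convert 11 into the benzyl methyl carbonate F4. Neutral palladium-catalysed decarboxylative benzylation of phenol 4 ([Pd(η3-C3H5)Cp], DPEphos, toluene, 60–80 °C) should then give 12.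

3. Step 5. At 200 °C the prenyl group may be lost. The freed phenol may also react further with its own 1,1-dimethylallyl group, by an abnormal Claisen shift or by closure to a dihydrobenzofuran. Silyl transfer between phenols may blur the regiocontrol.

   The fallback sets out from 5, comes back at 10, and replaces steps 3–6 by a cross-coupling, with no thermal rearrangement. Bromination (Br2, AcOH, rt) at the position ortho to 4-OH and para to 2-OH should give 5-bromo-2,4-dihydroxybenzaldehyde F5. TBSCl and imidazole in DMF should give the bis-silyl ether F6. A branched-selective (γ-selective) Suzuki–Miyaura coupling with prenylboronic acid pinacol ester should then give 10. It uses Pd with a biarylphosphine chosen for the branched product, K3PO4, MeCN–H2O, 70 °C. Any phenol bared by the phosphate is re-silylated before purification.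

Further compounds
F1 | step 10 | rac-1-[4,6-bis(TBSO)-2-hydroxy-3-(3-methylbut-2-en-1-yl)phenyl]-3-[2,4-bis(TBSO)-5-(2-methylbut-3-en-2-yl)phenyl]-3-hydroxypropan-1-one | CC(C)=CCc1c(O)c(C(=O)CC(O)c2cc(C(C)(C)C=C)c(O[Si](C)(C)C(C)(C)C)cc2O[Si](C)(C)C(C)(C)C)c(O[Si](C)(C)C(C)(C)C)cc1O[Si](C)(C)C(C)(C)C
F2 | step 10 | racemic tetra-TBS flavanone | C=CC(C)(C)c1cc(C2CC(=O)c3c(O[Si](C)(C)C(C)(C)C)cc(O[Si](C)(C)C(C)(C)C)c(CC=C(C)C)c3O2)c(O[Si](C)(C)C(C)(C)C)cc1O[Si](C)(C)C(C)(C)C
F3 | step 10 | (2R,4R)-cis-flavan-4-ol, tetra-TBS | C=CC(C)(C)c1cc([C@H]2C[C@@H](O)c3c(O[Si](C)(C)C(C)(C)C)cc(O[Si](C)(C)C(C)(C)C)c(CC=C(C)C)c3O2)c(O[Si](C)(C)C(C)(C)C)cc1O[Si](C)(C)C(C)(C)C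
F4 | step 8 | [2,4-bis(TBSO)-5-(2-methylbut-3-en-2-yl)phenyl]methyl methyl carbonate | COC(=O)OCc1cc(C(C)(C)C=C)c(O[Si](C)(C)C(C)(C)C)cc1O[Si](C)(C)C(C)(C)C
F5 | step 5 | 5-bromo-2,4-dihydroxybenzaldehyde | O=Cc1cc(Br)c(O)cc1O
F6 | step 5 | 5-bromo-2,4-bis(TBSO)benzaldehyde | O=Cc1cc(Br)c(O[Si](C)(C)C(C)(C)C)cc1O[Si](C)(C)C(C)(C)C
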